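In a one-step world each reagent has its own rate, and a second reagent leaves the first one's product alone. These flasks may be different: by the proposed steps Z and D both pass through Q, charged at 20 mol% of Z, and G goes on to L on Q as well.

common to all: Z 0.10 M; Q 20 mol%
- north: D 0.34 equiv; run made earlier
- south-west: D 2.8 equiv; run made earlier
- noon: D 0.250 equiv; time 5.0 d
- midnight: D 0.500 equiv; time 5.0 d
- winter: D 1.00 equiv; time 5.0 d
- dusk: D 2.00 equiv; time 5.0 d

| run | time / d | G / % | L / % |
|---|---|---|---|
| north | 0.417 | 8.5 | 0 |
| north | 1.25 | 24.7 | 2.5 |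
| north | 2.50 | 42.6 | 9.2 |
| north | 4.00 | 50.7 | 24.5 |
| north | 5.00 | 50.6 | 33.6 |
| south-west | 0.417 | 7.3 | 0.6 |
| south-west | 0.833 | 15.9 | 0.3 |
| south-west | 1.25 | 23.4 | 1.9 |
| south-west | 2.50 | 37.9 | 6.9 |
| south-west | 5.00 | 52.3 | 23.4 |

(each reading ± 1 percentage point)

- share of G in all that became G or L for noon, midnight, winter, dusk, in this order
- the course of these numbers from the first flask to the last (hardly changes / falls, then rises / falls all the way / rises all the way / rises, then falls)

- steps that have been proposed: Z + Q <-> J; J -> Q + G; D + Q <-> X; X -> Q + E; G + Q <-> L + Q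
- "hardly changes" means that all values lie within two and a half points (for a concentration: within two and a half percent of the largest)

I compare dusk with its neighbour, south-west, which carries 2.8 equiv of D against 2.00 equiv. At 5.00 d, north and south-west read G at 50.6 % and 52.3 %, a gap of 1.7 percentage points. Their L readings, 33.6 % and 23.4 %, lie wider apart, by 10 points. So I hold G level at the mean, 51.4 %, and let D act on L through free Q. I write the balance of Q, in fractions of its charge, with d the equivalents of D:

q + j + x = 1, with x = q·d/b, so q = (1 − j)/(1 + d/b)

Taking j alike in both runs, I let L at that time go as 1/(1 + d/b), which is my estimate, since L gathers over the whole run. The ratio of the two L readings then gives b: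

L(north)/L(south-west) = 1.44, so b = 5.30 equiv

This b, the equivalents of D at which X stands equal to Q, is a reading from two runs. Dusk carries less D than south-west, so I expect more L than south-west's:

L(dusk) = 26.0 %

The share of G (the selectivity for G) in dusk is then 66.5 %, and in noon 60.1 %, so my row rises.

The forecast prints 59.5 %, 61 %, 63 % and 66.5 %, and the course rises all the way. Its ground: “D takes some free Q as X, so L is more suppressed at high D”. At noon it stands a little below my number.

    Z + Q ⇌ J (K = 31.0 L mol⁻¹, k = 4.70 L mol⁻¹ h⁻¹)
    J → Q + G (k = 0.0850 h⁻¹)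
    D + Q ⇌ X (K = 2.20 L mol⁻¹, k = 2.50 L mol⁻¹ h⁻¹)
    X → Q + E (k = 0.100 h⁻¹)
    G + Q ⇌ L + Q, rate k5*[Q]*[G] forward; the back reaction follows from the equilibrium constant (K = 1.60, k = 0.830 L mol⁻¹ h⁻¹)

The flasks give 60.1 %, 61.0 %, 62.6 % and 65.5 %: rises all the way. With the step from D + Q to X struck out, dusk gives a share of 59.2 %. Now I put b to use on what stands at 5.00 d. Dusk holds Q at 59.8 % of the catalyst charged and D at 79 % of its charge, so x = q·d/b gives X at 17.8 %, and the flask holds 19.0 %. Noon, with Q at 77.9 % and D at 74 %, gives 2.73 %, and the flask holds 2.93 %.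

The runs are simulated from invented constants.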